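The numbers in the tables were computed with constants of no real substance, noise included.

The closed, stirred vessel holds 1.3 M of free monomer and 130 mM of initiator in both new flasks, and noon gets 0.390 M of transfer agent where spring gets 0.120 M.

all flasks: free monomer 1.3 M; initiator 130 mM

|  | transfer agent | protic impurity | remark | time |
|---|---|---|---|---|
| Saturday's | 0.16 M | 0.39 M | run made earlier |  |
| Thursday's | 0.21 M | 0.39 M | run made earlier |  |
| Wednesday's | 0.35 M | 0.39 M | run made earlier |  |
| noon | 0.390 M | 0.390 M |  | 50 h |
| spring | 0.120 M | 0.390 M |  | 50 h |

- which of the two ends with the longer chains by the average number of monomer units in a chain (chains begun, living or dead) ("neither" if they lie within 10%) (noon / spring / neither)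
- average number of monomer units in a chain (chains begun, living or dead) at the end, noon
- average number of monomer units in a chain (chains begun, living or dead) at the end, spring

Each initiator begins one chain, so if all of it reacts, the average length is the fraction of monomer in chains times the free monomer charged per initiator charged, 10.0, which I call the turnover ceiling. That leaves one thing to read from the runs, the fraction in chains.

| run | time / h | monomer in chains / % |
|---|---|---|
| Saturday's | 2.00 | 11.7 |
| Saturday's | 6.00 | 18.4 |
| Saturday's | 12.0 | 24.1 |
| Saturday's | 20.0 | 28.4 |
| Saturday's | 25.0 | 31.2 |
| Thursday's | 5.00 | 16.5 |
| Thursday's | 10.0 | 21.6 |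
| Thursday's | 15.0 | 25.3 |
| Thursday's | 20.0 | 26.9 |
| Thursday's | 25.0 | 28.2 |
| Wednesday's | 2.00 | 11.8 |
| Wednesday's | 6.00 | 16.0 |
| Wednesday's | 12.0 | 20.3 |
| Wednesday's | 20.0 | 22.6 |
| Wednesday's | 25.0 | 21.8 |

(standard deviation of a reading: 0.5 percentage points)

- the average divides the monomer in chains by the number of chains begun, living and dead together
- what may be going on: free monomer + initiator -> living end + monomer in chains; free monomer + living end -> monomer in chains + living end; living end + transfer agent -> dead chain; protic impurity + free monomer -> quenched substrate
- the earlier runs do not show the number of chains; that part of a forecast is a guess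

Saturday's run already reads 11.7% at 2.00 h, above the 10.0% that one unit per chain gives, so the initiator seems to react early. But the number of chains is not shown, so this stays a guess.

Wednesday's run, with 0.35 M of transfer agent, reads 22.6% at 20.0 h and 21.8% at 25.0 h. With a scatter of 0.5 percentage points these two readings cannot be told apart, and the first gives a length near 2.26. Saturday's run, with 0.16 M, is still rising at 31.2%, a length of 3.12.

Each living end dies on one transfer agent. Noon has 3.00 transfer agents per initiator charged and more transfer agent than Wednesday's run, so I expect about the length of Wednesday's run or a little less. In spring the transfer agent, charged below the initiator, is the limiting reagent of that death, and spring has less of it than Saturday's run and runs for 50 h, so I expect a length above the one Saturday's run reads at 25.0 h.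

The forecast says spring, with 2.2 for noon and 4.1 for spring: “Spring has less agent than ends, so some ends survive”.

The simulation gives spring, with 2.21 for noon and 4.25 for spring.

    free monomer + initiator → living end + monomer in chains (k = 0.0150 /M/min)
    free monomer + living end → monomer in chains + living end, rate k2*[living end]*[free monomer] (k = 0.00400 /M/min)
    living end + transfer agent → dead chain (kL = 0.00820 /M/min)
    protic impurity + free monomer → quenched substrate (k = 0.00550 /M/min)

With the initiator at 0% at the end of spring, the 42.5% of monomer in chains there times the ceiling gives 4.25. A neighbour of spring charged with 2.2 M of free monomer has a ceiling of 16.9. It ends with 46.3% in chains, which gives 7.83, and the simulated length of that neighbour is 7.83.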